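**Strategy.** Both dimethylcarbinol carbons of the target are treated as former lactone carbonyls. On ring A the C5 phenol oxygen and the carbinol carbon at the end of the C6 chain are the two ends of an opened dihydrocoumarin. On ring B the O–C(CH3)2 unit of the pyran fused at C4'/C5' is a coumarin carbonyl that has taken up two methyl groups. One treatment with a methylcerium reagent therefore forms all four C–CH3 bonds and frees the C5 and C4' phenols. The precursor is an isoflavone with a dihydrocoumarin lactone across O5/C6, a MOM ether at C8 and a 7-(methoxymethoxy)coumarin-6-yl group at C3, assembled under acidic conditions that the saturated lactone tolerates.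

Key step: step 7

Assumption: the target is built exactly as drawn, with ring A oxygenated at C5 and C8 (not C7) and the hydroxyalkyl chain at C6; malic acid is used as the racemate.

**Step 1**
Reactants: 1 2,4-dihydroxyphenylacetic acid; 2 (RS)-malic acid
Product: 3 (7-hydroxy-2-oxo-2H-chromen-6-yl)acetic acid
Conditions: conc. H2SO4, 100 °C; ice-water; aq. NaHCO3, then HCl
Reagents that add atoms: (RS)-malic acid 2, OC(CC(O)=O)C(O)=O
Why: von Pechmann condensation: hot sulfuric acid turns malic acid into formylacetic acid (loss of CO and water), which attacks the resorcinol ring para to the 2-OH and ortho to the 4-OH and lactonises onto the 4-OH, the normal course for 4-substituted resorcinols and the one that places the acetic acid arm at C6 and the free phenol at C7 of the coumarin.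

**Step 2**
Reactants: 3 (7-hydroxy-2-oxo-2H-chromen-6-yl)acetic acid
Product: 5 (7-methoxy-2-oxo-2H-chromen-6-yl)acetic acid, via methyl ester 4 (not isolated)
Conditions: MeI (3 equiv), K2CO3, DMF, rt; concentrate; then 3 M aq. HCl, AcOH, 90 °C
Reagents that add atoms: iodomethane, CI; water, O
Why: Williamson O-methylation of the acidic 7-OH (the carboxylate is esterified at the same time) followed by acid-catalysed hydrolysis of the methyl ester, which leaves the coumarin and the aryl methyl ether intact; the ether stops this phenol from lactonising onto the acid or adding to the ketone during step 4.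

**Step 3**
Reactants: 6 scopoletin (7-hydroxy-6-methoxy-2H-chromen-2-one)
Product: 7 7-hydroxy-6-methoxy-3,4-dihydro-2H-chromen-2-one (dihydroscopoletin)
Conditions: H2 (1 atm), 10% Pd/C, EtOAc–AcOH, rt
Reagents that add atoms: none
Why: Heterogeneous hydrogenation of the conjugated C3=C4 bond of a coumarin over palladium is the standard entry to 3,4-dihydrocoumarins and leaves the arene, the phenol and the methyl ether untouched; the non-alcoholic solvent avoids transesterification of the new aryl ester.

**Step 4**
Reactants: 5 (7-methoxy-2-oxo-2H-chromen-6-yl)acetic acid; 7 7-hydroxy-6-methoxy-3,4-dihydro-2H-chromen-2-one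
Product: 9 6-methoxy-9-(7-methoxy-2-oxo-2H-chromen-6-yl)-3,4-dihydro-2H,10H-pyrano[2,3-f]chromene-2,10-dione, via deoxybenzoin 8 (not isolated)
Conditions: BF3·OEt2 (solvent), 85 °C; cool; then DMF, MeSO2Cl, 60 °C; aq. NaOAc
Reagents that add atoms: N,N-dimethylformamide, CN(C)C=O
Why: Friedel–Crafts acylation in BF3·OEt2 (O-acylation followed by a Fries-type shift) should place the acyl group ortho to the only free phenol of 7, at C8, because C6 carries the methoxy group and the para carbon C4a is substituted, and the Vilsmeier-type iminium salt from DMF and MsCl then aminomethylenates the activated CH2 so that the 7-OH closes ring C with loss of dimethylamine (deoxybenzoin route to isoflavones); a stray ketone at C5 would have no ortho hydroxyl and could not give an isoflavone, and the acidic medium spares the aryl ester lactone that amine or alkoxide reagents would open.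

**Step 5**
Reactants: 9 6-methoxy-9-(7-methoxy-2-oxo-2H-chromen-6-yl)-3,4-dihydro-2H,10H-pyrano[2,3-f]chromene-2,10-dione
Product: 10 6-hydroxy-9-(7-hydroxy-2-oxo-2H-chromen-6-yl)-3,4-dihydro-2H,10H-pyrano[2,3-f]chromene-2,10-dione
Conditions: BBr3 (6 equiv), CH2Cl2, −78 °C → rt; ice-water
Reagents that add atoms: none
Why: Boron tribromide cleaves aryl methyl ethers by bromide attack on the O-methyl carbon of the boron-complexed ether, whereas both lactones are aryl esters with no sp3 C–O bond to cleave and the chromone is inert, so only the two methoxy groups should be removed.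

**Step 6**
Reactants: 10 6-hydroxy-9-(7-hydroxy-2-oxo-2H-chromen-6-yl)-3,4-dihydro-2H,10H-pyrano[2,3-f]chromene-2,10-dione
Product: 11 6-(methoxymethoxy)-9-[7-(methoxymethoxy)-2-oxo-2H-chromen-6-yl]-3,4-dihydro-2H,10H-pyrano[2,3-f]chromene-2,10-dione
Conditions: MOMCl (3 equiv), i-Pr2NEt, CH2Cl2–DMF, 0 °C → rt
Reagents that add atoms: chloromethyl methyl ether, COCCl
Why: Williamson-type alkylation of the two phenols with MOMCl under a hindered, non-nucleophilic amine base is routine and does not open the dihydrocoumarin, and the resulting acetals are inert to organometallic reagents and keep O7 of the coumarin as an ether.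

**Step 7**
Reactants: 11 6-(methoxymethoxy)-9-[7-(methoxymethoxy)-2-oxo-2H-chromen-6-yl]-3,4-dihydro-2H,10H-pyrano[2,3-f]chromene-2,10-dione; 12 methylmagnesium bromide
Product: 13 5-hydroxy-6-(3-hydroxy-3-methylbutyl)-3-{4-hydroxy-5-[(1Z)-3-hydroxy-3-methylbut-1-en-1-yl]-2-(methoxymethoxy)phenyl}-8-(methoxymethoxy)-4H-chromen-4-one
Conditions: anhydrous CeCl3 (10 equiv), MeMgBr (10 equiv), THF, −78 °C; add 11; −78 → 0 °C; sat. aq. NH4Cl
Reagents that add atoms: methylmagnesium bromide 12, C[Mg]Br
Why: Methylcerium dichloride, formed from MeMgBr and CeCl3, adds to the dihydrocoumarin carbonyl, the tetrahedral intermediate expels the C5 phenoxide and the resulting methyl ketone takes a second methyl to give the C6 3-hydroxy-3-methylbutyl chain, while the coumarin carbonyl follows the same course by 1,2-addition, opening to the Z-enone phenoxide and a second 1,2-addition. The closest known reaction type is the double addition of methyl Grignard or methyllithium reagents to dihydrocoumarins and coumarins, which gives 2-(3-hydroxy-3-methylbutyl)phenols and (Z)-2-(3-hydroxy-3-methylbut-1-enyl)phenols. No ring is closed and no stereocentre is made; the Z geometry of the new allylic alcohol is the cis C3=C4 bond of the lactone carried over, since neither conjugate addition nor enolisation touches it. The step needs both lactone carbonyls to react before C4 and C2 of ring C: the aryl ester on ring A is the most electrophilic site and should react first at −78 °C, and the C5 phenoxide it releases chelates and conjugates with the C4 carbonyl, so the chromone becomes a poor acceptor before the slower coumarin is consumed. The oxophilic, weakly basic cerium reagent keeps every addition 1,2 and suppresses enolisation of the intermediate methyl ketones, and the MOM ether on O7 of the coumarin prevents that carbonyl from being deactivated by a phenoxide.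

**Step 8**
Reactants: 13 5-hydroxy-6-(3-hydroxy-3-methylbutyl)-3-{4-hydroxy-5-[(1Z)-3-hydroxy-3-methylbut-1-en-1-yl]-2-(methoxymethoxy)phenyl}-8-(methoxymethoxy)-4H-chromen-4-one
Product: 14 5,8-dihydroxy-3-(7-hydroxy-2,2-dimethyl-2H-chromen-6-yl)-6-(3-hydroxy-3-methylbutyl)-4H-chromen-4-one
Conditions: HCl (about 1 M) in MeOH, rt → 40 °C
Reagents that add atoms: none
Why: Acid ionises the allylic, benzylic tertiary alcohol (its cation is stabilised by the ortho C4' and para C2' oxygens) and the C4' phenol captures it at the CMe2 carbon in a six-membered cyclodehydration that the Z geometry permits, while the same acid removes both MOM acetals by exchange with methanol; the saturated tertiary alcohol on the C6 chain and the chelated C5-OH should react far more slowly under these dilute conditions.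

**Compound list**
1 | 2,4-dihydroxyphenylacetic acid | OC(=O)Cc1ccc(O)cc1O | starting material
2 | (RS)-malic acid (racemic 2-hydroxybutanedioic acid) | OC(CC(O)=O)C(O)=O | starting material
3 | (7-hydroxy-2-oxo-2H-chromen-6-yl)acetic acid | OC(=O)Cc1cc2ccc(=O)oc2cc1O | intermediate
4 | methyl (7-methoxy-2-oxo-2H-chromen-6-yl)acetate | COC(=O)Cc1cc2ccc(=O)oc2cc1OC | intermediate (not isolated)
5 | (7-methoxy-2-oxo-2H-chromen-6-yl)acetic acid | OC(=O)Cc1cc2ccc(=O)oc2cc1OC | intermediate
6 | scopoletin (7-hydroxy-6-methoxy-2H-chromen-2-one) | COc1cc2ccc(=O)oc2cc1O | starting material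
7 | 7-hydroxy-6-methoxy-3,4-dihydro-2H-chromen-2-one (dihydroscopoletin) | COc1cc2CCC(=O)Oc2cc1O | intermediate
8 | 7-hydroxy-6-methoxy-8-[(7-methoxy-2-oxo-2H-chromen-6-yl)acetyl]-3,4-dihydro-2H-chromen-2-one (deoxybenzoin) | COc1cc2CCC(=O)Oc2c(C(=O)Cc3cc4ccc(=O)oc4cc3OC)c1O | intermediate (not isolated)
9 | 6-methoxy-9-(7-methoxy-2-oxo-2H-chromen-6-yl)-3,4-dihydro-2H,10H-pyrano[2,3-f]chromene-2,10-dione (8-methoxyisoflavone with a dihydrocoumarin lactone across O5/C6 and a 7-methoxycoumarin-6-yl group at C3) | O=C1CCc2cc(OC)c3occ(-c4cc5ccc(=O)oc5cc4OC)c(=O)c3c2O1 | intermediate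
10 | 6-hydroxy-9-(7-hydroxy-2-oxo-2H-chromen-6-yl)-3,4-dihydro-2H,10H-pyrano[2,3-f]chromene-2,10-dione (the corresponding C8, C2' diphenol) | O=C1CCc2cc(O)c3occ(-c4cc5ccc(=O)oc5cc4O)c(=O)c3c2O1 | intermediate
11 | 6-(methoxymethoxy)-9-[7-(methoxymethoxy)-2-oxo-2H-chromen-6-yl]-3,4-dihydro-2H,10H-pyrano[2,3-f]chromene-2,10-dione (bis-lactone isoflavone, precursor of the key step) | O=C1CCc2cc(OCOC)c3occ(-c4cc5ccc(=O)oc5cc4OCOC)c(=O)c3c2O1 | intermediate
12 | methylmagnesium bromide | C[Mg]Br | starting material
13 | 5-hydroxy-6-(3-hydroxy-3-methylbutyl)-3-{4-hydroxy-5-[(1Z)-3-hydroxy-3-methylbut-1-en-1-yl]-2-(methoxymethoxy)phenyl}-8-(methoxymethoxy)-4H-chromen-4-one | CC(C)(O)CCc1cc(OCOC)c2occ(-c3cc(/C=C\C(C)(C)O)c(O)cc3OCOC)c(=O)c2c1O | intermediate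
14 | 5,8-dihydroxy-3-(7-hydroxy-2,2-dimethyl-2H-chromen-6-yl)-6-(3-hydroxy-3-methylbutyl)-4H-chromen-4-one | CC(C)(O)CCc1cc(O)c2occ(-c3cc4c(cc3O)OC(C)(C)C=C4)c(=O)c2c1O | target

**Step count.** Total: 8 steps. Longest linear sequence: 7 steps (steps 1, 2, 4, 5, 6, 7, 8 from 2,4-dihydroxyphenylacetic acid); the scopoletin branch joins at step 4.

**Steps most likely to fail**

First, step 7. The methyl nucleophile may add to ring C (conjugate addition at C2 or attack at C4) while the slower coumarin carbonyl is still being consumed, or the second addition at the coumarin may stall at the enone stage. The fallback sets out from 11 and returns at 13. The aryl ester of ring A is first opened without any carbon nucleophile by brief methanolysis (K2CO3, MeOH, 0 °C), which should give methyl 3-{5-hydroxy-8-(methoxymethoxy)-3-[7-(methoxymethoxy)-2-oxo-2H-chromen-6-yl]-4-oxo-4H-chromen-6-yl}propanoate F1 with a free, chelated C5-OH. F1 is then treated with excess MeLi in THF at −78 °C. The first equivalent forms the C5 phenoxide that guards C4 before any methyl addition begins, and the ester and the coumarin should each take up two methyl groups to give 13.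

Second, step 4. Acyl transfer to the flanked C8 position may be slow in BF3·OEt2, so that the reaction stops at the aryl ester stage, and the arylacetic acid may degrade on prolonged heating. The fallback sets out from 5 and 7 and returns at 8, then 9. Carbodiimide esterification (EDC·HCl, DMAP, CH2Cl2) should give 6-methoxy-2-oxo-3,4-dihydro-2H-chromen-7-yl (7-methoxy-2-oxo-2H-chromen-6-yl)acetate F2. Its Fries rearrangement in neat CF3SO3H at 0 °C to room temperature can only deliver the acyl group to C8, the single open position ortho to O7. Isolated 8 is then closed to 9 with DMF, BF3·OEt2 and MeSO2Cl as in the second half of step 4.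

Third, step 1. In hot sulfuric acid the ortho-hydroxy arylacetic acid may lactonise to the benzofuranone, which deactivates the ring toward the Pechmann alkylation, and ring sulfonation may compete. The fallback sets out from 1 and returns at 4. Fischer esterification (MeOH, cat. H2SO4, reflux) should give methyl 2,4-dihydroxyphenylacetate F3. Palladium-catalysed hydroarylation of ethyl propiolate with lactonisation (Pd(OAc)2, NaOAc, HCO2H, room temperature) should then give methyl (7-hydroxy-2-oxo-2H-chromen-6-yl)acetate F4. O-Methylation (MeI, K2CO3, DMF) gives 4, which is hydrolysed to 5 as in step 2.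

**Further compounds**
F1 | step 7 | methyl 3-{5-hydroxy-8-(methoxymethoxy)-3-[7-(methoxymethoxy)-2-oxo-2H-chromen-6-yl]-4-oxo-4H-chromen-6-yl}propanoate | COC(=O)CCc1cc(OCOC)c2occ(-c3cc4ccc(=O)oc4cc3OCOC)c(=O)c2c1O
F2 | step 4 | 6-methoxy-2-oxo-3,4-dihydro-2H-chromen-7-yl (7-methoxy-2-oxo-2H-chromen-6-yl)acetate | COc1cc2CCC(=O)Oc2cc1OC(=O)Cc1cc2ccc(=O)oc2cc1OC
F3 | step 1 | methyl 2,4-dihydroxyphenylacetate | COC(=O)Cc1ccc(O)cc1O
F4 | step 1 | methyl (7-hydroxy-2-oxo-2H-chromen-6-yl)acetate | COC(=O)Cc1cc2ccc(=O)oc2cc1O
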